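## Retrosynthetic overview

1. Last bond formed: the aryl O–CH2 ether (Mitsunobu), which splits the target into 7-hydroxy-8-methoxycoumarin and a C10 epoxy-alcohol lactone of equal size.
2. Epoxy-alcohol lactone ⇐ Sharpless epoxidation of the E-allylic alcohol ⇐ Pd cyclocarbonylation of a homopropargylic alcohol, which closes the α-methylene lactone.
3. That enyne diol ⇐ (R)-epichlorohydrin as a C3 linchpin: acetylide opening, Zr-catalysed methylalumination/formaldehyde capture (E-trisubstituted allylic alcohol), epoxide re-closure, second acetylide opening.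
4. Coumarin ⇐ Pechmann-type annulation of 2-methoxyresorcinol with ethyl propiolate ⇐ resorcinol via the bis-MOM ether, ortho-lithiation/borylation/oxidation and O-methylation.
5. Ring order: pyranone ring onto the benzene ring (coumarin arm); lactone ring, then oxirane (other arm); the two arms are joined last.

Assumption: the target is exactly the stereoisomer in the SMILES, i.e. (S) at the lactone carbinol carbon and (R,R) at the oxirane, with the aryloxymethyl group cis to the oxirane methyl.

Note: no bond to the carbinol carbon from epichlorohydrin is ever broken. Its CIP descriptor changes along the route (R in 13–17, S in 18, R in 19, S in 20 and 21) only because substituent priorities change.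

## Route

Step 1
Reactants: 1 resorcinol (benzene-1,3-diol)
Product: 2 1,3-bis(methoxymethoxy)benzene
Conditions: NaH (2.4 equiv), MOMCl (2.4 equiv), DMF, 0 °C → rt
Reagents that add atoms: chloromethyl methyl ether, COCCl
Why: Williamson-type O-alkylation of both phenoxides gives the bis-MOM acetal, whose two oxygens later direct lithiation to the carbon between them.

Step 2
Reactants: 2 1,3-bis(methoxymethoxy)benzene
Product: 5 2,6-bis(methoxymethoxy)phenol, via aryllithium 3 (not isolated), via aryl boronate 4 (not isolated)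
Conditions: n-BuLi (1.2 equiv), THF, 0 °C → rt; B(OMe)3, −78 °C → rt; then AcOH, 30% H2O2, 0 °C → rt
Reagents that add atoms: n-butyllithium, [Li]CCCC (lithium of 3); trimethyl borate, COB(OC)OC (boron and methoxy groups of 4); hydrogen peroxide, OO (phenolic oxygen of 5)
Why: Directed ortho-metalation occurs at C2, flanked by both OMOM groups, and borylation followed by peroxide oxidation (1,2-aryl shift from boron to oxygen) puts the hydroxyl exactly there.

Step 3
Reactants: 5 2,6-bis(methoxymethoxy)phenol
Product: 6 2-methoxy-1,3-bis(methoxymethoxy)benzene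
Conditions: MeI (1.5 equiv), K2CO3, DMF, rt
Reagents that add atoms: iodomethane, CI
Why: Williamson ether synthesis (SN2 methylation of the only free phenoxide) fixes the future 8-methoxy group.

Step 4
Reactants: 6 2-methoxy-1,3-bis(methoxymethoxy)benzene
Product: 7 2-methoxybenzene-1,3-diol
Conditions: conc. HCl (cat.), MeOH, 50 °C
Reagents that add atoms: none
Why: Acid-catalysed acetal exchange with methanol removes both MOM groups while the aryl methyl ether is inert.

Step 5
Reactants: 7 2-methoxybenzene-1,3-diol; 8 ethyl propiolate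
Product: 9 7-hydroxy-8-methoxy-2H-chromen-2-one
Conditions: ZnCl2 (1.0 equiv), dioxane, 100 °C
Reagents that add atoms: none
Why: Pechmann-type condensation: hydroarylation of the propiolate at C4 (ortho to one OH, para to the other; C4 and C6 are equivalent) and lactonisation onto the adjacent OH can give only the 7-hydroxy-8-methoxy isomer.

Step 6
Reactants: 10 (R)-epichlorohydrin; 11 acetylene
Product: 13 (2R)-1-chloropent-4-yn-2-ol, via ethynyllithium 12 (not isolated)
Conditions: HC≡CH, n-BuLi, THF, −78 °C; BF3·OEt2; then 10, −78 °C; H2O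
Reagents that add atoms: n-butyllithium, [Li]CCCC (lithium of 12)
Why: BF3-promoted alkynylation of an epoxide (Yamaguchi–Hirao reaction) is an SN2 opening at the unsubstituted oxirane carbon, so the stereocentre of 10 is carried over untouched and becomes the lactone carbinol carbon.

Step 7
Reactants: 13 (2R)-1-chloropent-4-yn-2-ol
Product: 16 (2E,5R)-6-chloro-3-methylhex-2-ene-1,5-diol, via alkenylalane 14 (not isolated), via lithium aluminate 15 (not isolated)
Conditions: Me3Al (3.5 equiv), Cp2ZrCl2 (0.25 equiv), CH2Cl2, 0 °C → rt; evaporate; n-BuLi, THF–hexane, −78 °C; (CH2O)n, −78 °C → rt; cold aq. HCl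
Reagents that add atoms: trimethylaluminium, C[Al](C)C (C3 methyl; AlMe2 groups of 14 and 15); n-butyllithium, [Li]CCCC (butyl and lithium of 15); formaldehyde (as paraformaldehyde), C=O (C1 and its oxygen)
Why: Negishi Zr-catalysed carboalumination adds methyl and aluminium syn with aluminium on the terminal carbon, and the alkenyl aluminate is hydroxymethylated with retention, so the E-trisubstituted allylic alcohol is formed without touching the carbinol centre.

Step 8
Reactants: 16 (2E,5R)-6-chloro-3-methylhex-2-ene-1,5-diol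
Product: 17 (2E)-3-methyl-4-[(2R)-oxiran-2-yl]but-2-en-1-ol
Conditions: K2CO3 (1.5 equiv), MeOH, 0 °C → rt
Reagents that add atoms: none
Why: Intramolecular Williamson reaction (the secondary alkoxide displaces the neighbouring primary chloride) regenerates a terminal epoxide without breaking any bond at the stereocentre.

Step 9
Reactants: 17 (2E)-3-methyl-4-[(2R)-oxiran-2-yl]but-2-en-1-ol
Product: 18 (2E,5S)-3-methyloct-2-en-7-yne-1,5-diol
Conditions: LiC≡CH·H2NCH2CH2NH2 (3 equiv), DMSO, rt; aq. NH4Cl
Reagents that add atoms: lithium acetylide–ethylenediamine complex, [Li]C#C.NCCN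
Why: SN2 opening of the terminal epoxide by acetylide at the CH2 carbon gives the homopropargylic alcohol with the stereocentre retained, and the E-allylic alkoxide cannot reach the oxirane intramolecularly.

Step 10
Reactants: 18 (2E,5S)-3-methyloct-2-en-7-yne-1,5-diol
Product: 19 (5R)-5-[(2E)-4-hydroxy-2-methylbut-2-en-1-yl]-3-methylideneoxolan-2-one
Conditions: PdCl2 (5 mol %), SnCl2 (5 mol %), PPh3 (10 mol %), CO (7 atm), MeCN, 75 °C
Reagents that add atoms: carbon monoxide, [C-]#[O+]
Why: Pd-catalysed cyclocarbonylation of a homopropargylic alcohol (alkoxycarbonyl-palladium formation, syn insertion of the alkyne, protonolysis) closes the α-methylene-γ-butyrolactone, and only the secondary hydroxyl can form the five-membered ring.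

Step 11
Reactants: 19 (5R)-5-[(2E)-4-hydroxy-2-methylbut-2-en-1-yl]-3-methylideneoxolan-2-one
Product: 20 (5S)-5-{[(2R,3R)-3-(hydroxymethyl)-2-methyloxiran-2-yl]methyl}-3-methylideneoxolan-2-one
Conditions: Ti(OiPr)4 (10 mol %), D-(−)-diethyl tartrate (12 mol %), t-BuOOH (2 equiv, in decane), 4 Å molecular sieves, CH2Cl2, −20 °C
Reagents that add atoms: tert-butyl hydroperoxide, CC(C)(C)OO
Why: Sharpless asymmetric epoxidation is reagent-controlled: D-(−)-tartrate gives the (2R,3R)-oxirane from an E-3-methylalk-2-en-1-ol (the mirror image of the (2S,3S) sense that L-(+)-tartrate gives with geraniol), and the electron-poor methylene lactone is not oxidised.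

Step 12
Reactants: 20 (5S)-5-{[(2R,3R)-3-(hydroxymethyl)-2-methyloxiran-2-yl]methyl}-3-methylideneoxolan-2-one; 9 7-hydroxy-8-methoxy-2H-chromen-2-one
Product: 21 7-{[(2R,3R)-3-methyl-3-{[(2S)-4-methylidene-5-oxooxolan-2-yl]methyl}oxiran-2-yl]methoxy}-8-methoxy-2H-chromen-2-one (CNP0318299.1)
Conditions: PPh3 (1.3 equiv), DIAD (1.3 equiv), THF, 0 °C → rt
Reagents that add atoms: none
Why: Mitsunobu etherification: the acidic 7-hydroxycoumarin (pKa about 8) displaces the oxyphosphonium at the primary CH2 by SN2 under near-neutral conditions, so no stereocentre is involved and the oxirane and the Michael-acceptor lactone survive.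

## Compound list

1 | resorcinol (benzene-1,3-diol) | Oc1cccc(O)c1 | starting material
2 | 1,3-bis(methoxymethoxy)benzene | COCOc1cccc(OCOC)c1 | intermediate
3 | [2,6-bis(methoxymethoxy)phenyl]lithium | [Li]c1c(OCOC)cccc1OCOC | intermediate
4 | dimethyl [2,6-bis(methoxymethoxy)phenyl]boronate | COCOc1cccc(OCOC)c1B(OC)OC | intermediate
5 | 2,6-bis(methoxymethoxy)phenol | COCOc1cccc(OCOC)c1O | intermediate
6 | 2-methoxy-1,3-bis(methoxymethoxy)benzene | COCOc1cccc(OCOC)c1OC | intermediate
7 | 2-methoxybenzene-1,3-diol | COc1c(O)cccc1O | intermediate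
8 | ethyl propiolate | C#CC(=O)OCC | starting material
9 | 7-hydroxy-8-methoxy-2H-chromen-2-one | COc1c(O)ccc2ccc(=O)oc12 | intermediate
10 | (R)-epichlorohydrin, (2R)-2-(chloromethyl)oxirane | ClC[C@H]1CO1 | starting material
11 | acetylene | C#C | starting material
12 | ethynyllithium | [Li]C#C | intermediate
13 | (2R)-1-chloropent-4-yn-2-ol | ClC[C@H](O)CC#C | intermediate
14 | [(1E,4R)-5-chloro-4-(dimethylalumanyloxy)-2-methylpent-1-en-1-yl]dimethylalumane | C[Al](C)/C=C(\C)C[C@H](CCl)O[Al](C)C | intermediate
15 | lithium butyl[(1E,4R)-5-chloro-4-(dimethylalumanyloxy)-2-methylpent-1-en-1-yl]dimethylaluminate | [Li+].CCCC[Al-](C)(C)/C=C(\C)C[C@H](CCl)O[Al](C)C | intermediate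
16 | (2E,5R)-6-chloro-3-methylhex-2-ene-1,5-diol | OC/C=C(\C)C[C@H](CCl)O | intermediate
17 | (2E)-3-methyl-4-[(2R)-oxiran-2-yl]but-2-en-1-ol | OC/C=C(\C)C[C@@H]1CO1 | intermediate
18 | (2E,5S)-3-methyloct-2-en-7-yne-1,5-diol | OC/C=C(\C)C[C@H](CC#C)O | intermediate
19 | (5R)-5-[(2E)-4-hydroxy-2-methylbut-2-en-1-yl]-3-methylideneoxolan-2-one | C=C1C[C@@H](C/C(C)=C/CO)OC1=O | intermediate
20 | (5S)-5-{[(2R,3R)-3-(hydroxymethyl)-2-methyloxiran-2-yl]methyl}-3-methylideneoxolan-2-one | C=C1C[C@@H](C[C@@]2(C)O[C@@H]2CO)OC1=O | intermediate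
21 | 7-{[(2R,3R)-3-methyl-3-{[(2S)-4-methylidene-5-oxooxolan-2-yl]methyl}oxiran-2-yl]methoxy}-8-methoxy-2H-chromen-2-one | C=C1C[C@@H](C[C@@]2(C)O[C@@H]2COc2ccc3ccc(=O)oc3c2OC)OC1=O | target

## Step count and risks

Total step count: 12 (steps 1–5 coumarin arm, steps 6–11 lactone arm, step 12 union).
Longest linear sequence: 7 steps (steps 6–12, from 10 and 11 to 21).

Steps most likely to fail:

Step 7. The one-pot methylalumination–hydroxymethylation is run on a free β-chloro alcohol; aluminate formation or paraformaldehyde capture may be inefficient. The fallback sets out from 13 and comes back at 16. The same Me3Al/Cp2ZrCl2 carboalumination is quenched with I2 to isolate (2R,4E)-1-chloro-5-iodo-4-methylpent-4-en-2-ol F1. C1 is then introduced by Pd-catalysed methoxycarbonylation (PdCl2(PPh3)2, CO 1 atm, MeOH, NaOAc, 50 °C) to give methyl (2E,5R)-6-chloro-5-hydroxy-3-methylhex-2-enoate F2, whose E geometry keeps the hydroxyl away from the ester. Reduction with i-Bu2AlH (CH2Cl2, −78 °C) gives 16.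

Step 10. The cyclocarbonylation runs with a free allylic alcohol present, and the Pd/SnCl2 couple can ionise allylic alcohols. The fallback sets out from 17 and comes back at 19, building the lactone by enolate chemistry instead of CO insertion. Epoxide 17 is opened with the aluminium enolate of tert-butyl acetate (LiN(iPr)2, then Et2AlCl, THF, −78 → −20 °C) to give tert-butyl (4S,6E)-4,8-dihydroxy-6-methyloct-6-enoate F3. Lactonisation (pyridinium p-toluenesulfonate, toluene, 60 °C) gives (5S)-5-[(2E)-4-hydroxy-2-methylbut-2-en-1-yl]oxolan-2-one F4. Treatment with LiN(iPr)2 (2.2 equiv) and dimethyl(methylidene)ammonium iodide gives the Mannich base (5S)-3-[(dimethylamino)methyl]-5-[(2E)-4-hydroxy-2-methylbut-2-en-1-yl]oxolan-2-one F5 (C3 epimers). MeI converts it into {[(5S)-5-[(2E)-4-hydroxy-2-methylbut-2-en-1-yl]-2-oxooxolan-3-yl]methyl}trimethylammonium iodide F6, and aq. NaHCO3/CH2Cl2 eliminates the amine to give 19.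

Step 12. The Mitsunobu reaction is run on an epoxy alcohol that also carries a Michael-acceptor lactone; PPh3 or phenoxide may add to the methylene lactone, or the oxirane may open. The fallback sets out from 19 and 9 and comes back at 21, moving the epoxidation after the union. Alcohol 19 is converted (CBr4, PPh3, CH2Cl2, 0 °C) into (5R)-5-[(2E)-4-bromo-2-methylbut-2-en-1-yl]-3-methylideneoxolan-2-one F7. Phenol 9 is alkylated with it (K2CO3, acetone, rt) to give 8-methoxy-7-{[(2E)-3-methyl-4-[(2R)-4-methylidene-5-oxooxolan-2-yl]but-2-en-1-yl]oxy}-2H-chromen-2-one F8. Shi epoxidation (D-fructose-derived ketone, KHSO5 as 2KHSO5·KHSO4·K2SO4, K2CO3 buffer pH 10.5, MeCN–dimethoxymethane–H2O, 0 °C) then attacks only the electron-rich trisubstituted alkene. This ketone gives the (R,R)-oxirane from E-trisubstituted alkenes, the same facial sense as step 11, so the product is 21.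

## Further compounds

F1 | step 7 | (2R,4E)-1-chloro-5-iodo-4-methylpent-4-en-2-ol | ClC[C@H](O)C/C(C)=C/I
F2 | step 7 | methyl (2E,5R)-6-chloro-5-hydroxy-3-methylhex-2-enoate | COC(=O)/C=C(\C)C[C@H](CCl)O
F3 | step 10 | tert-butyl (4S,6E)-4,8-dihydroxy-6-methyloct-6-enoate | CC(C)(C)OC(=O)CC[C@@H](C/C(C)=C/CO)O
F4 | step 10 | (5S)-5-[(2E)-4-hydroxy-2-methylbut-2-en-1-yl]oxolan-2-one | O=C1CC[C@@H](C/C(C)=C/CO)O1
F5 | step 10 | (5S)-3-[(dimethylamino)methyl]-5-[(2E)-4-hydroxy-2-methylbut-2-en-1-yl]oxolan-2-one | CN(C)CC1C[C@@H](C/C(C)=C/CO)OC1=O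
F6 | step 10 | {[(5S)-5-[(2E)-4-hydroxy-2-methylbut-2-en-1-yl]-2-oxooxolan-3-yl]methyl}trimethylammonium iodide | C[N+](C)(C)CC1C[C@@H](C/C(C)=C/CO)OC1=O.[I-]
F7 | step 12 | (5R)-5-[(2E)-4-bromo-2-methylbut-2-en-1-yl]-3-methylideneoxolan-2-one | C=C1C[C@@H](C/C(C)=C/CBr)OC1=O
F8 | step 12 | 8-methoxy-7-{[(2E)-3-methyl-4-[(2R)-4-methylidene-5-oxooxolan-2-yl]but-2-en-1-yl]oxy}-2H-chromen-2-one | C=C1C[C@@H](C/C(C)=C/COc2ccc3ccc(=O)oc3c2OC)OC1=O
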